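The numbers in the tables stem from a simulated flask from invented constants; the scatter is artificial.

I would back maple, as your hunch does, but I put a ceiling on your quick number.

| flask | free monomer | initiator | temperature | remark | time |
|---|---|---|---|---|---|
| Saturday's | 0.29 M | 7 mM | −15 °C | run made earlier |  |
| Sunday's | 0.29 M | 10 mM | 20 °C | run made earlier |  |
| Monday's | 0.43 M | 14 mM | −15 °C | run made earlier |  |
| maple | 0.29 M | 14 mM | 50 °C |  | 2.5 d |
| elm | 0.29 M | 14 mM | 20 °C |  | 2.5 d |
| larch | 0.29 M | 14 mM |  | at 50 °C until 20 h, from then on at −10 °C | 2.5 d |
| alder | 0.29 M | 14 mM | −10 °C |  | 2.5 d |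

- Saturday's (time / d: monomer in chains / %, free monomer / %): 6.00: 1, 102; 12.0: 0, 100; 20.0: 1, 99; 25.0: 0, 101; 30.0: 0, 99; 40.0: 2, 98
- Sunday's (time / d: monomer in chains / %, free monomer / %): 0.500: 2, 97; 0.833: 5, 96; 1.67: 4, 95; 2.00: 8, 93; 4.00: 17, 82; 8.00: 37, 59
- Monday's (time / d: monomer in chains / %, free monomer / %): 3.00: 0, 102; 5.00: 1, 102; 10.0: 0, 101; 20.0: 1, 99; 40.0: 0, 97

(each reading ± 1.5 percentage points)

* the flask that comes out highest in amount of monomer in chains, in percent of the free monomer charged, or "all alike" when all lie within 1.5 percentage points (maple / elm / larch / alder / all alike)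
* monomer in chains at the end, in percent of the free monomer charged, maple
* monomer in chains at the end, in percent of the free monomer charged, elm
* monomer in chains at the end, in percent of the free monomer charged, larch
* monomer in chains at the end, in percent of the free monomer charged, alder

- the numbers in the tables scatter with a standard deviation of 1.5 percentage points

1. Let x be the fraction of charged free monomer consumed, and N the initiator charge. I assume that monomer is lost in proportion to the chains present, while consumption goes with N. Loss per unit of x then grows with x and falls with N.

2. Integrating gives loss = (B/N) times x squared, and chains = x minus that loss. B/N is a kind of selectivity factor.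

3. Sunday's last reading, at 8.00 d, has 59% free and 37% in chains, so 4.00% of the charge is in neither. With a scatter of 1.5 points per reading, this is a weak reading. It gives the loss charge, 2.38 mM, which is the fraction lost at full consumption times the initiator charge.

4. For maple I take x near one, and that is an assumption, for the warmest run stands at 20 °C. At 14 mM my loss is then 17.0%, so my rule gives maple's chains a ceiling of 83.0%.

5. Larch gets 20 h of heat against maple's 2.5 d, so I expect a smaller x in larch. Scaling Sunday's consumption by charge and time gives elm x = 20.6%. Alder sits near the cold of Saturday's run, which still had 98% free after 40.0 d.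

The forecast also picks maple, with 92% for maple, 16% for elm, 75% for larch and 0.2% for alder, on the ground that “Maple then nears completion”, and its maple stands above my ceiling.

The flasks give maple as highest: maple 74.6%, elm 13.5%, larch 66.6%, alder 0.122%.

    free monomer + initiator → living end + monomer in chains (k = 0.0310 /M/min, Ea = 85.0 kJ/mol)
    free monomer + living end → monomer in chains + living end, rate k2*[living end]*[free monomer] (k = 0.110 /M/min, Ea = 79.0 kJ/mol)
    free monomer + monomer in chains → side product (k = 0.00110 /M/min, Ea = 78.0 kJ/mol)
    initiator ⇌ dormant form (K = 28.0, k = 0.00140 /min, Ea = 116 kJ/mol, ΔH = −8.00 kJ/mol)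
    monomer in chains → over-reaction product (k = 2.90 × 10⁻⁵ /min, Ea = 125 kJ/mol)
    (constants at 50 °C)

Maple ends with 0.45% of its free monomer left, so my loss of 16.8% stands against 18.3% of side product, and its 6.59% of over-reaction product lies outside my rule. Maple's chains end below the ceiling. The neighbouring flask is larch with 0.0035 M of initiator, a quarter of larch's charge. This neighbour ends with 64.8% free, so x = 35.2%, and I reckon a loss of 8.43% and chains of 26.8%. That flask holds 8.32% of side product and 26.3% of monomer in chains.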